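The numbers of this flask belong to no real substance; the flask was simulated.

4 questions are put about the flasks below, and the candidate must first say where the material ends and then how far along that road each flask stands at the reading.

all flasks: solid substrate 0.40 M; time 4.0 h
- eta: temperature 115 °C
- zeta: at 90 °C until 3.0 h, from then on at 115 °C
- beta: temperature 90 °C

- the best flask by amount of target, in percent of the solid substrate charged; "all alike" if 1.5 percentage points covers them all (eta / zeta / beta / all alike)
- amount of target at the end, in percent of the solid substrate charged, eta
- amount of target at the end, in percent of the solid substrate charged, zeta
- amount of target at the end, in percent of the solid substrate charged, beta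

- solid, in amounts per volume of the solution: solid substrate
- the list of constants is for 90 °C, to be carried to other temperatures by the activation energies
- at the start none of the solid substrate is in solution
- what has only dissolved of solid substrate counts as not reacted

    solid substrate ⇌ starting material, rate k1*(cs1 - [starting material]) while solid is left; crystals form when [starting material] > cs1 (cs1 = 0.31 M, k1 = 0.132 /min)
    intermediate B → intermediate C (k2 = 0.0103 /min, Ea2 = 126 kJ/mol)
    intermediate C → decomposed reagent (k3 = 0.00919 /min, Ea3 = 106 kJ/mol)
    target → over-reaction product (k4 = 8.59 × 10⁻⁴ /min, Ea4 = 109 kJ/mol)
    starting material → intermediate A (k5 = 0.00713 /min, Ea5 = 105 kJ/mol)
    intermediate C → target (k6 = 0.0334 /min, Ea6 = 106 kJ/mol)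
    intermediate A → intermediate B (k7 = 0.00279 /min, Ea7 = 113 kJ/mol)
    (constants at 90 °C)

Where does the charge end? Every reaction arrow runs one way, so the dissolved material passes through intermediates A and B to intermediate C, where it splits. The share of what leaves intermediate C that becomes target is 78.4%, the target share, a branching fraction that follows from the selectivity factor k6/k3 of 3.63, and it is the same at both temperatures because the two branches have equal activation energies. Target then passes on to over-reaction product, so [target] must rise and fall.

How fast is that end approached? The conversion of intermediate A into intermediate B has the smallest constant of the chain, but the constant of the conversion of starting material before it is larger by a factor of just 2.56, so I let these two steps share the control and call neither alone the rate-limiting step. I take the dissolving as instant, since 7.58 min is short against the 140 min of the next step. From 90 °C to 115 °C, the conversion of starting material speeds up by 9.4, that of intermediate A by 11 and that of intermediate C into decomposed reagent by 9.6, and the others follow from the ratio of activation energies.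

And eta? Its chain takes 56.2 min on average, and target has a half-life of 78.9 min there, so the remaining time leaves 19.9% of it, and my figure for eta is 15.6%.

But does a mean transit serve in beta? It does not, because that transit, 619 min, exceeds the run. So I treat the first two steps as a series and the rest as a lag of 121 min, and 9.70% gets through, which gives 7.61% for beta.

And zeta? By my reckoning, at the change 27.7% is still starting material and 53.9% intermediate A. The hot hour, less a lag of 9.05 min, brings the part past intermediate A to 79.1%. If target ages for about half that hour, 76.8% survives, which gives 47.7% for zeta. My choice is zeta.

The forecast says zeta, with 17.6% for eta, 45% for zeta and 8% for beta, on the ground that “Zeta builds up the intermediates cold and then heats for one hour”. It stands above my figures for eta and beta and below mine for zeta.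

The simulation gives zeta as best, with 17.6% for eta, 45.2% for zeta and 8.21% for beta, so the forecast held on each count.

In zeta, the half-life of intermediate A by its step to intermediate B is 4.1 h in the cold, longer than the 3.0 h before the change, and at the change 52.9% of the charge stands as intermediate A against 3.95% as target. The final target in zeta is 57.7% of the target share. In the neighbour with 1.0 M of solid substrate, the target share applied to its 13.8% of decomposed reagent gives 50.1% for target and over-reaction product together; the computed amounts are 39.3% and 11.0%.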